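## Retrosynthetic overview

1. The target comes from its di-tert-butyl ester by one acidolysis. No ring of the target has to be built, because the arene is bought.
2. The aryl C(=O)–CH= bond is cut to a 3-substituted salicylaldehyde and tert-butyl (2E,4E)-hepta-2,4-dien-6-ynoate. They are joined by chelation-assisted Rh hydroacylation, with an acyl-metal acting as acyl anion equivalent at the electrophilic end of the vinylogous acceptor.
3. The CHO group comes from ortho-formylation of the free phenol. The (E)-enoate comes from half-reduction and Wittig olefination of a seven-membered aryl lactone.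
4. Key step: the ArCH(CH3)–CH2 bond is cut to the acrolein homoenolate (chiral triazolylidene) and an ortho-quinone methide, joined in a [4+3] annulation. Two electrophilic carbons are joined, and the (R) centre is set from a racemic sulfone.
5. Ring order: the benzene ring is purchased, the benzoxepinone (the only ring formed) is made in step 2, and it is opened again in step 3.

Assumption: the triazolium salt is used as the enantiomer that delivers the (R)-lactone in step 2; the sense must be checked by chiral HPLC and rotation on the first run, and both enantiomers of the salt are commercial; (2E)-pent-2-en-4-yn-1-ol is taken as a catalogue compound.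

## Route

Step 1
Reactants: 1 1-(2-hydroxy-5-methoxyphenyl)ethan-1-one
Product: 3 4-methoxy-2-[1-(4-methylbenzenesulfonyl)ethyl]phenol (racemic), via benzylic alcohol 2 (not isolated)
Conditions: NaBH4 (1.0 equiv), MeOH, 0 °C → rt, 1 h; then 3 M aq HCl to pH 1, 4-MeC6H4SO2Na (1.5 equiv), rt, 16 h, one pot; crystallise
Reagents that add atoms: sodium 4-methylbenzenesulfinate, Cc1ccc(cc1)S(=O)[O-].[Na+]
Why: Borohydride reduction of the aryl ketone is followed by acid-promoted SN1-type substitution at the phenol-activated benzylic position, where the soft sulfur of the sulfinic acid is the best nucleophile present and the crystalline sulfone is the thermodynamic sink; the new centre is left racemic because step 2 erases it.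

Step 2 (key step)
Reactants: 3 4-methoxy-2-[1-(4-methylbenzenesulfonyl)ethyl]phenol (racemic); 4 acrolein
Product: 8 (5R)-7-methoxy-5-methyl-4,5-dihydro-1-benzoxepin-2(3H)-one, via ortho-quinone methide 5 (not isolated), via carbene-bound homoenolate 6 (not isolated), via acyl azolium phenoxide 7 (not isolated)
Conditions: the appropriate enantiomer of cis-2-(2,4,6-trimethylphenyl)-5a,10b-dihydro-4H,6H-indeno[2,1-b][1,2,4]triazolo[4,3-d][1,4]oxazin-2-ium tetrafluoroborate (10 mol%), Cs2CO3 (1.5 equiv), 4 Å molecular sieves, toluene, 0 °C → rt; 4 (3 equiv) added by syringe pump over 6 h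
Reagents that add atoms: none
Why: Proposed new method: the carbene adds to acrolein and a proton shift gives the extended Breslow intermediate 6, whose terminal CH2 (normally the electrophilic beta carbon) attacks the equally electrophilic methide carbon of planar (E)-5, which Cs2CO3 releases from both enantiomers of 3, after which tautomerisation gives 7 and its phenoxide closes on the acyl azolium to form the lactone and free the carbene; the indane wall leaves one face of 6 open, and the enol O–H···O=C hydrogen bond together with azolium/phenoxide stacking fixes which face of 5 lies on it, so the choice of catalyst enantiomer sets C5 as R; the closest known chemistry is the carbene-catalysed homoenolate [4+3] annulation of beta-substituted enals with ortho-quinone methides, here extended to acrolein and to a methyl-bearing methide so that the stereocentre sits on the electrophile.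

Step 3
Reactants: 8 (5R)-7-methoxy-5-methyl-4,5-dihydro-1-benzoxepin-2(3H)-one; 9 tert-butyl (triphenylphosphoranylidene)acetate
Product: 12 tert-butyl (2E,6R)-6-(2-hydroxy-5-methoxyphenyl)hept-2-enoate, via lactol 10 (not isolated), via hydroxy aldehyde 11 (not isolated)
Conditions: iBu2AlH (1.1 equiv), CH2Cl2, −78 °C, 1 h; MeOH quench at −78 °C; then 9 (1.8 equiv), −78 °C → rt, 12 h; aq potassium sodium tartrate work-up
Reagents that add atoms: none
Why: This is half-reduction of an aryl lactone followed by Wittig olefination: at −78 °C the tetrahedral aluminium hemiacetal survives until the quench, lactol 10 opens to aldehyde 11, and the stabilised ylide gives the (E)-enoate (typically above 95:5) without touching the benzylic stereocentre, which has no acidic hydrogen.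

Step 4
Reactants: 12 tert-butyl (2E,6R)-6-(2-hydroxy-5-methoxyphenyl)hept-2-enoate
Product: 14 tert-butyl (2E,6R)-6-(3-formyl-2-hydroxy-5-methoxyphenyl)hept-2-enoate, via salicyl alcohol 13 (not isolated)
Conditions: MgCl2 (anhydrous, 2 equiv), Et3N (4 equiv), paraformaldehyde (6 equiv), MeCN, reflux, 4 h; cold 1 M HCl work-up
Reagents that add atoms: paraformaldehyde (reacts as formaldehyde), C=O
Why: In this Casnati–Skattebøl ortho-formylation the magnesium phenoxide delivers formaldehyde to the only free ortho position to give 13, which a second formaldehyde oxidises by Oppenauer-type hydride transfer, and the mild base leaves the enoate, the tert-butyl ester and the stereocentre alone.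

Step 5
Reactants: 15 (2E)-pent-2-en-4-yn-1-ol; 9 tert-butyl (triphenylphosphoranylidene)acetate
Product: 17 tert-butyl (2E,4E)-hepta-2,4-dien-6-ynoate, via enynal 16 (not isolated)
Conditions: MnO2 (activated, 10 equiv), 9 (1.2 equiv), CH2Cl2, rt, 24 h; filter, chromatograph
Reagents that add atoms: none
Why: In this tandem allylic oxidation–Wittig olefination MnO2 oxidises only the allylic alcohol, and the volatile, unstable enynal 16 is trapped as it forms by the stabilised ylide to give the new E double bond, while the existing E double bond is retained.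

Step 6
Reactants: 14 tert-butyl (2E,6R)-6-(3-formyl-2-hydroxy-5-methoxyphenyl)hept-2-enoate; 17 tert-butyl (2E,4E)-hepta-2,4-dien-6-ynoate
Product: 18 tert-butyl (2E,4E,6E)-8-{3-[(2R,5E)-7-tert-butoxy-7-oxohept-5-en-2-yl]-2-hydroxy-5-methoxyphenyl}-8-oxoocta-2,4,6-trienoate
Conditions: [RhCl(cod)]2 (2.5 mol%), Fe(C5H4PPh2)2 (dppf, 5 mol%), Na2CO3 (10 mol%), toluene, 80 °C; 17 (1.3 equiv) added over 2 h
Reagents that add atoms: none
Why: In this chelation-assisted intermolecular alkyne hydroacylation the phenoxide holds monovalent rhodium next to the aldehyde C–H bond, oxidative addition gives a five-membered acyl rhodium hydride chelate that does not decarbonylate, syn hydrometallation puts rhodium on the unhindered terminal alkyne carbon (also the electrophilic end of the vinylogous acceptor), and reductive elimination forms the acyl–vinyl bond with E geometry, while the internal electron-poor alkenes and the stereocentre are spectators.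

Step 7
Reactants: 18 tert-butyl (2E,4E,6E)-8-{3-[(2R,5E)-7-tert-butoxy-7-oxohept-5-en-2-yl]-2-hydroxy-5-methoxyphenyl}-8-oxoocta-2,4,6-trienoate
Product: 19 (2E,4E,6E)-8-{3-[(2R,5E)-6-carboxyhex-5-en-2-yl]-2-hydroxy-5-methoxyphenyl}-8-oxoocta-2,4,6-trienoic acid (CNP0274934.1)
Conditions: CF3CO2H/CH2Cl2 1:3, 0 °C → rt, 3 h; evaporate, triturate
Reagents that add atoms: none
Why: Acidolysis of both tert-butyl esters by an E1 pathway (loss of 2-methylpropene) needs no nucleophile or base, so the electron-poor triene, the 2-hydroxyaryl ketone (kept open by its hydrogen bond and conjugation) and the stereocentre survive.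

## Compound list

1 | 1-(2-hydroxy-5-methoxyphenyl)ethan-1-one | COc1ccc(O)c(C(C)=O)c1 | starting material
2 | 2-(1-hydroxyethyl)-4-methoxyphenol, racemic, not isolated | COc1ccc(O)c(C(C)O)c1 | intermediate
3 | 4-methoxy-2-[1-(4-methylbenzenesulfonyl)ethyl]phenol, racemic | COc1ccc(O)c(C(C)S(=O)(=O)c2ccc(C)cc2)c1 | intermediate
4 | acrolein (prop-2-enal) | C=CC=O | starting material
5 | (6E)-6-ethylidene-4-methoxycyclohexa-2,4-dien-1-one (ortho-quinone methide), not isolated | C/C=C1\C=C(OC)C=CC1=O | intermediate
6 | extended Breslow intermediate (homoenolate equivalent): 1-hydroxyprop-2-en-1-ylidene adduct of acrolein on the carbene carbon of the N-mesityl cis-aminoindanol-derived triazolylidene (catalyst stereochemistry not shown in 6 or 7), not isolated | OC(C=C)=C1N(c5c(C)cc(C)cc5C)N=C2N1C3c4ccccc4CC3OC2 | intermediate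
7 | acyl azolium phenoxide zwitterion: (4R)-4-(5-methoxy-2-oxidophenyl)pentanoyl group on the carbene carbon of the same triazolium, not isolated | COc1ccc([O-])c(c1)[C@H](C)CCC(=O)C1=[N+](c5c(C)cc(C)cc5C)N=C2N1C3c4ccccc4CC3OC2 | intermediate
8 | (5R)-7-methoxy-5-methyl-4,5-dihydro-1-benzoxepin-2(3H)-one | COc1ccc2c(c1)[C@H](C)CCC(=O)O2 | intermediate
9 | tert-butyl (triphenylphosphoranylidene)acetate | CC(C)(C)OC(=O)C=P(c1ccccc1)(c1ccccc1)c1ccccc1 | starting material
10 | (5R)-7-methoxy-5-methyl-2,3,4,5-tetrahydro-1-benzoxepin-2-ol, both C2 epimers, not isolated | COc1ccc2c(c1)[C@H](C)CCC(O)O2 | intermediate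
11 | (4R)-4-(2-hydroxy-5-methoxyphenyl)pentanal, not isolated | COc1ccc(O)c([C@H](C)CCC=O)c1 | intermediate
12 | tert-butyl (2E,6R)-6-(2-hydroxy-5-methoxyphenyl)hept-2-enoate | COc1ccc(O)c([C@H](C)CC/C=C/C(=O)OC(C)(C)C)c1 | intermediate
13 | tert-butyl (2E,6R)-6-[2-hydroxy-3-(hydroxymethyl)-5-methoxyphenyl]hept-2-enoate, present as its magnesium salt, not isolated | COc1cc(CO)c(O)c([C@H](C)CC/C=C/C(=O)OC(C)(C)C)c1 | intermediate
14 | tert-butyl (2E,6R)-6-(3-formyl-2-hydroxy-5-methoxyphenyl)hept-2-enoate | COc1cc(C=O)c(O)c([C@H](C)CC/C=C/C(=O)OC(C)(C)C)c1 | intermediate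
15 | (2E)-pent-2-en-4-yn-1-ol | C#C/C=C/CO | starting material
16 | (2E)-pent-2-en-4-ynal, not isolated | C#C/C=C/C=O | intermediate
17 | tert-butyl (2E,4E)-hepta-2,4-dien-6-ynoate | C#C/C=C/C=C/C(=O)OC(C)(C)C | intermediate
18 | tert-butyl (2E,4E,6E)-8-{3-[(2R,5E)-7-tert-butoxy-7-oxohept-5-en-2-yl]-2-hydroxy-5-methoxyphenyl}-8-oxoocta-2,4,6-trienoate | COc1cc(C(=O)/C=C/C=C/C=C/C(=O)OC(C)(C)C)c(O)c([C@H](C)CC/C=C/C(=O)OC(C)(C)C)c1 | intermediate
19 | (2E,4E,6E)-8-{3-[(2R,5E)-6-carboxyhex-5-en-2-yl]-2-hydroxy-5-methoxyphenyl}-8-oxoocta-2,4,6-trienoic acid | COc1cc(C(=O)/C=C/C=C/C=C/C(=O)O)c(O)c([C@H](C)CC/C=C/C(=O)O)c1 | target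

## Step count and risks

Total step count: 7. Longest linear sequence: 6 (1 → 3 → 8 → 12 → 14 → 18 → 19). Step 5 is the single side-branch step.

**Step 2 (most risky).**
- Acrolein can oligomerise or annulate with itself.
- Beta-protonation of 6 can divert the reaction to an enolate [4+2] product.
- Compound 5 can tautomerise to the vinylphenol.
- The ee may be modest because the stereocentre lies on the electrophile.

The fallback sets out from 1 and comes back at 8. Ketone 1 is olefinated with the ylide from (2-carboxyethyl)triphenylphosphonium bromide, which is itself a beta-carbanion of propionic acid (KOtBu, 3.3 equiv, THF). This gives (3E)-4-(2-hydroxy-5-methoxyphenyl)pent-3-enoic acid F1. Carboxylate-directed asymmetric hydrogenation follows (H2 6 atm, Et3N, MeOH). The catalyst is [Ir(cod)(L)][B(C6H3-3,5-(CF3)2)4], with L = 7-[bis(3,5-di-tert-butylphenyl)phosphanyl]-7'-(4-benzyl-4,5-dihydro-1,3-oxazol-2-yl)-1,1'-spirobiindane, and the ligand enantiomer is picked to give R. The product is (4R)-4-(2-hydroxy-5-methoxyphenyl)pentanoic acid F2. High-dilution ring closure with N-ethyl-N'-(3-dimethylaminopropyl)carbodiimide hydrochloride and catalytic 4-dimethylaminopyridine in CH2Cl2 gives lactone 8.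

**Step 6.** The electron-poor dienyne may give the branched regioisomer, may oligomerise on rhodium, or may react too slowly next to the hindered phenoxide.

The fallback sets out from 14 and 17 and comes back at 18. The polarity is inverted to a nucleophilic alkyne followed by an internal redox step. Compound 14 is first converted into its lithium phenoxide with LiN(SiMe3)2 (THF, −78 °C). It is then treated with the lithium acetylide made from 17 and LiN(SiMe3)2. This gives tert-butyl (2E,4E)-8-{3-[(2R,5E)-7-tert-butoxy-7-oxohept-5-en-2-yl]-2-hydroxy-5-methoxyphenyl}-8-hydroxyocta-2,4-dien-6-ynoate F3 as both carbinol epimers. Base-catalysed redox isomerisation of this electron-deficient propargylic alcohol (1,4-diazabicyclo[2.2.2]octane, 20 mol%, toluene, rt) proceeds through the allenol and delivers the (E)-enone 18.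

**Step 3.** The aryloxide is a good leaving group, so the aluminium hemiacetal may collapse early and be over-reduced to the diol.

The fallback sets out from 8 and comes back at 11. Lactone 8 is opened with MeNH(OMe)·HCl and iPrMgCl (THF, −20 °C) to (4R)-4-(2-hydroxy-5-methoxyphenyl)-N-methoxy-N-methylpentanamide F4. Its chelated tetrahedral adduct with LiAlH4 (2.2 equiv, THF, −40 °C) cannot be reduced further and releases aldehyde 11 on work-up. Aldehyde 11 is then treated with 9 as in the route to give 12.

## Further compounds

F1 | step 2 | (3E)-4-(2-hydroxy-5-methoxyphenyl)pent-3-enoic acid | COc1ccc(O)c(/C(C)=C/CC(=O)O)c1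
F2 | step 2 | (4R)-4-(2-hydroxy-5-methoxyphenyl)pentanoic acid | COc1ccc(O)c([C@H](C)CCC(=O)O)c1
F3 | step 6 | tert-butyl (2E,4E)-8-{3-[(2R,5E)-7-tert-butoxy-7-oxohept-5-en-2-yl]-2-hydroxy-5-methoxyphenyl}-8-hydroxyocta-2,4-dien-6-ynoate (both C8 epimers) | COc1cc(C(O)C#C/C=C/C=C/C(=O)OC(C)(C)C)c(O)c([C@H](C)CC/C=C/C(=O)OC(C)(C)C)c1
F4 | step 3 | (4R)-4-(2-hydroxy-5-methoxyphenyl)-N-methoxy-N-methylpentanamide | COc1ccc(O)c([C@H](C)CCC(=O)N(C)OC)c1
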